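A closed, stirred vessel holds substrate and catalyst, and a solid reagent feeds coupling partner into the solution.

    coupling partner + catalyst + intermediate → catalyst + target (k1 = 25000 M⁻² s⁻¹)
    substrate + catalyst → catalyst + intermediate (k2 = 1000 M⁻¹ s⁻¹)
    catalyst + target → catalyst + over-reaction product (k3 = 850 M⁻¹ s⁻¹)
    solid reagent ⇌ coupling partner, rate k4*(cs4 - [coupling partner]) while solid is left; crystals form when [coupling partner] > cs4 (cs4 = 47 mM, k4 = 0.023 s⁻¹)

substrate 0.10 M; solid reagent 0.200 M; catalyst 0.12 mM; time 12 s

- how much target there is at 12 s, in percent of the substrate charged
- concentration of coupling partner in solution at 12 s, in percent of saturation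

1. **Quantity.** The balance level of the coupling partner is the quasi-steady concentration at which dissolution equals coupling. It is the dissolution coefficient times the solubility, divided by that coefficient plus the coupling pull (coupling constant times catalyst times intermediate).

2. **Time, by hand.** Substrate has a half-life of 5.8 s, so 76.3% of it has reacted by 12 s. Dissolution can deliver at most 13.0%; this reckoning counts half of that as spent, which leaves 69.8% as intermediate. The pull is then 0.209 s⁻¹, faster than the dissolution coefficient of 0.023 s⁻¹. So the balance level is 4.65 mM, or 9.89% of saturation.

3. **Target, by hand.** Supply over loss gives a target ceiling of 10.6%. With the coupling flow taken to rise evenly from zero, and a target half-life of 6.8 s, the reckoning commits to 4.49%.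

4. **Catalyst, by hand.** The ceiling falls as catalyst rises, while conversion and pull rise with it.

5. **Substrate, by hand.** It acts through the intermediate in the pull.

6. **Solid reagent, by hand.** Its charge stands in neither formula, and at most 6.49% of it dissolves by 12 s.

7. **Forecast.** The forecast gives 4.8% and 10.4%, on the ground that “Dissolution is the bottleneck”. Both lie above this reckoning.

8. **Simulation.** The flask gives 4.85% and 10.4%. Settings rank by effect on target as time (1.6 points), then catalyst (0.7 points), then substrate (0.63 points), then solid reagent (under 0.05 points).

At 12.0 s the flask makes coupling partner 0.950 times as fast as it uses it up. With the simulated intermediate of 69.3%, the balance level becomes 4.68 mM, against 4.91 mM in solution. The same flask read at 30 s holds 72.2% intermediate, so its balance level is 4.51 mM, and that later reading shows 4.43 mM of coupling partner. Its target, 8.94%, stands below the ceiling of 10.6%.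

All constants are those of an exercise; the rest is arithmetic.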